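The numbers in the tables stem from a simulated flask on assumed constants; scatter was added.

**Closed balance.** In a closed flask the charge stays put: target plus the fraction left, in whatever form, equals the solid substrate charged. So we reckon with the fraction left.

| flask | solid substrate | temperature | remark | time |
|---|---|---|---|---|
| Thursday's | 20 mM | 80 °C | the very flask that is asked about, followed so far |  |
| Wednesday's | 10 mM | 75 °C | run made earlier |  |
| flask | 20 mM | 80 °C |  | 80 min |

| run | time / min | target / % |
|---|---|---|
| Thursday's | 12.0 | 22 |
| Thursday's | 25.0 | 24 |
| Thursday's | 40.0 | 27 |
| Thursday's | 50.0 | 26 |
| Thursday's | 60.0 | 23 |
| Thursday's | 80.0 | 22 |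
| Wednesday's | 0.500 | 0 |
| Wednesday's | 1.00 | 2 |
| Wednesday's | 1.50 | 5 |
| Wednesday's | 2.00 | 9 |
| Wednesday's | 2.50 | 11 |
| Wednesday's | 3.00 | 15 |

(scatter of a reading: 1.5 percentage points)

- solid substrate is a solid; its amount is given per volume of the solution
- target taken out counts as made
- at the start none of the solid substrate is in solution

- delta: change nothing and wait 40 min more
- eta: at 80 min raise the temperature by 15 K, then wait 40 min
- alpha: at 80 min take out 90% of the target then present, then wait 40 min

* target, in percent of the solid substrate first charged, at 80 min
* what to do for the largest gain in target; "none" if nothing gains more than 2 percentage points (delta / eta / alpha / none)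
* target present, with what was taken out counted in, in percent of the solid substrate first charged, after delta
* target present, with what was taken out counted in, in percent of the solid substrate first charged, after eta

**Main step.** Take first a one-way step from solid substrate to target. The fraction left then falls towards zero, and Wednesday's run, at 15% after 3.00 min and still rising, looks like that.

**Return step.** Thursday's run does not: it reads 22% at 12.0 min and 22% at 80.0 min. A return step stops the fraction left short of zero. Thursday's readings average 24.0%, good to 0.61 percentage points. We call this f, the plateau share: the part of what the flask holds that stands as target once it stops moving (the equilibrium yield). The fraction left is then 76.0%.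

**The rest.** Dissolution adds a delay: Wednesday's run reads 0% at 0.500 min. Thursday's flask is already near f at its first reading, so we expect f at 80 min and after waiting. No plateau was read at another temperature, so for heating we simply keep f. For removal we assume, untested, that f is a share of what remains. Taking out a share x = 90% of the target leaves 78.4% of the charge, which refills to f of itself. The gain is x·f·(1−f), or 16 points.

**The forecast.** It gives 24% now, 24% after waiting and 29% after heating, and it chooses alpha. It parts from our reckoning on heating: “Solubility would probably rise modestly”.

**The result.** The flask gives 24.2% now, 24.2% after waiting and 23.0% after heating. The best option is alpha, which gains 17 points.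

    solid substrate ⇌ starting material, rate k1*(cs1 - [starting material]) while solid is left; crystals form when [starting material] > cs1 (solubility = 12.0 mM, k = 0.370 /min)
    starting material ⇌ target (K = 1.90, k = 0.250 /min, Ea = 96.0 kJ/mol, ΔH = −24.0 kJ/mol)
    starting material ⇌ dormant form (K = 0.740, k = 0.350 /min, Ea = 93.0 kJ/mol, ΔH = −35.0 kJ/mol)
    starting material ⇌ isomer of the product (K = 4.20, k = 0.0160 /min, Ea = 95.0 kJ/mol, ΔH = −22.0 kJ/mol)
    target ⇌ isomer of the product (k = 0.370 /min, Ea = 112 kJ/mol)
    (constants at 80 °C)

**What stands.** The step between starting material and target, taken by itself and both ways together, relaxes with a half-life of 1.82 min, far shorter than the 80 min of the asked flask. In that flask at 80 min, its backward rate stands at >99.9% of its forward rate. Held through heating, f misses by 1.00 point, and the forecast by 6 points.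

**Second flask.** For a flask kept at 65 °C, with amounts and time as in the asked flask, f carried over from Thursday's run gives 24.0%. The computed target there is 24.1%.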